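**Plan**

- Retrosynthesis: the acetyl group is traced back to a glycol (one C–C cleavage) and the ring-A phenol and aldehyde to their acetals. Next the aryl C6–O bond of the 1,3-dioxine is cut (isoquinoline C6 to the acetal oxygen), which leaves a 3-aryl-isochroman lactol. Then the lactone C1–O bond and the C3–C4 bond are cut, giving a ring-A methallyl benzoate and an isoquinoline-7-carbaldehyde, both made from one keto ester derived from methyl orsellinate.
- Enabling feature: the acetal carbon C1 is the anomeric carbon of a 3-aryl isochroman. Its hydroxyl can stand 1,3-cis to the isoquinolin-7-yl group on C3, next to isoquinoline C6, so forming the C6–O bond closes the six-membered 1,3-dioxine as the last ring.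
- Forward order: common keto ester; pyridine ring of the isoquinoline by ammonia condensation; union of the halves at C3–C4 by allylboration; isochromanone ring by lactonisation; lactol; 1,3-dioxine by palladium C–O coupling; unmasking.
- Stereochemistry: C3 and C4 come from a reagent-controlled anti allylboration (isopinocampheyl groups on boron, E allyl unit). C1 follows from C3 in the ring closure. The acetyl group is carried as isopropenyl and then as a glycol acetonide, so C4–H is not acidic until the last step.

Key step: step 15

Remark: C1, C3 and C4 are isochroman locants (C1 lactone or acetal carbon, C3 the O–CH–isoquinolinyl carbon, C4 the CH bearing the acetyl group or its mask); C6, C7 and C8 are isoquinoline locants. The carbinol carbon created in step 12 is carried as both epimers because it becomes the carbonyl carbon in step 17.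

**Route**

Step 1
Reactants: 1 methyl orsellinate
Product: 2 methyl 2-hydroxy-4-(methoxymethoxy)-6-methylbenzoate
Conditions: MOMCl, iPr2NEt, CH2Cl2, 0 °C to rt
Reagents that add atoms: chloromethyl methyl ether, COCCl
Why: O-alkylation (Williamson type) should occur at the 4-hydroxyl, because the 2-hydroxyl is tied up in a hydrogen bond to the ester and is much less nucleophilic.

Step 2
Reactants: 2 methyl 2-hydroxy-4-(methoxymethoxy)-6-methylbenzoate
Product: 3 methyl 3-formyl-2-hydroxy-4-(methoxymethoxy)-6-methylbenzoate
Conditions: MgCl2, Et3N, (CH2O)n, MeCN, reflux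
Reagents that add atoms: formaldehyde (as paraformaldehyde), C=O
Why: Magnesium-mediated ortho-formylation (Casnati–Skattebøl type) delivers formaldehyde only ortho to the free hydroxyl, and C3 is the one open ortho position; a second formaldehyde oxidises the hydroxymethyl intermediate to the aldehyde.

Step 3
Reactants: 3 methyl 3-formyl-2-hydroxy-4-(methoxymethoxy)-6-methylbenzoate
Product: 4 methyl 3-formyl-2-methoxy-4-(methoxymethoxy)-6-methylbenzoate
Conditions: MeI, K2CO3, DMF, 40 °C
Reagents that add atoms: iodomethane, CI
Why: Williamson etherification of the remaining phenol, whose potassium salt forms readily in DMF despite chelation, fixes the methoxy group that becomes C8–OMe of the isoquinoline and the ring-A methoxy group.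

Step 4
Reactants: 4 methyl 3-formyl-2-methoxy-4-(methoxymethoxy)-6-methylbenzoate
Product: 5 methyl 3-(1,3-dioxolan-2-yl)-2-methoxy-4-(methoxymethoxy)-6-methylbenzoate
Conditions: TMSOCH2CH2OTMS, TMSOTf (cat.), CH2Cl2, −78 to −20 °C; pyridine quench
Reagents that add atoms: 1,2-bis(trimethylsilyloxy)ethane, C[Si](C)(C)OCCO[Si](C)(C)C
Why: Noyori acetalisation under aprotic, cold conditions should protect the aldehyde against the carbanion and hydride steps ahead without cleaving the MOM ether.

Step 5
Reactants: 5 methyl 3-(1,3-dioxolan-2-yl)-2-methoxy-4-(methoxymethoxy)-6-methylbenzoate; 6 N-methoxy-N-methylacetamide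
Product: 7 methyl 3-(1,3-dioxolan-2-yl)-2-methoxy-4-(methoxymethoxy)-6-(2-oxopropyl)benzoate
Conditions: LiN(iPr)2, THF, −78 °C; then 6; NH4Cl
Reagents that add atoms: none
Why: Lateral lithiation of the ortho-toluate (benzylic deprotonation to an ester-stabilised anion) followed by Weinreb acylation, whose chelated tetrahedral intermediate prevents over-addition, gives the keto ester that serves both halves.

Step 6
Reactants: 7 methyl 3-(1,3-dioxolan-2-yl)-2-methoxy-4-(methoxymethoxy)-6-(2-oxopropyl)benzoate
Product: 8 1-[4-(1,3-dioxolan-2-yl)-2-(hydroxymethyl)-3-methoxy-5-(methoxymethoxy)phenyl]propan-2-ol (racemic)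
Conditions: LiAlH4, THF, 0 °C to rt
Reagents that add atoms: none
Why: Hydride reduction with LiAlH4 takes the hindered ester and the ketone to the diol while the acetal and the MOM ether are inert; the carbinol centre is erased in the next step.

Step 7
Reactants: 8 1-[4-(1,3-dioxolan-2-yl)-2-(hydroxymethyl)-3-methoxy-5-(methoxymethoxy)phenyl]propan-2-ol
Product: 11 6-hydroxy-8-methoxy-3-methylisoquinoline-7-carbaldehyde, via keto aldehyde 9 (not isolated), via protected isoquinoline 10 (not isolated)
Conditions: (COCl)2, DMSO, CH2Cl2, −78 °C; Et3N, −78 to 0 °C; NH4OAc, MeOH, rt; then 2 M HCl, 50 °C; neutralise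
Reagents that add atoms: ammonium acetate, CC(=O)[O-].[NH4+]; water, O
Why: Swern oxidation activates both hydroxyls before base is added, so the 1,5-keto aldehyde should form without lactol oxidation; ammonia then condenses with both carbonyls to close the pyridine ring (isoquinoline synthesis from a 2-acetonylbenzaldehyde), and aqueous acid frees the C6 phenol and the C7 aldehyde.

Step 8
Reactants: 11 6-hydroxy-8-methoxy-3-methylisoquinoline-7-carbaldehyde
Product: 12 7-formyl-8-methoxy-3-methylisoquinolin-6-yl trifluoromethanesulfonate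
Conditions: PhNTf2, Et3N, CH2Cl2/DMF, rt
Reagents that add atoms: N-phenylbis(trifluoromethanesulfonimide), O=S(=O)(N(c1ccccc1)S(=O)(=O)C(F)(F)F)C(F)(F)F
Why: Phenol triflation with the mild triflimide reagent installs the leaving group for the later C–O coupling and avoids sulfonylation of the ring nitrogen.

Step 9
Reactants: 7 methyl 3-(1,3-dioxolan-2-yl)-2-methoxy-4-(methoxymethoxy)-6-(2-oxopropyl)benzoate
Product: 13 methyl 3-(1,3-dioxolan-2-yl)-2-methoxy-4-(methoxymethoxy)-6-(2-methylprop-2-en-1-yl)benzoate
Conditions: Zn, CH2Br2, TiCl4, THF, 0 °C to rt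
Reagents that add atoms: dibromomethane, BrCBr
Why: Lombardo–Takai methylenation uses a non-basic gem-dimetallic reagent, so the enolisable benzylic ketone should become the 1,1-disubstituted alkene without enolisation and without attack on the hindered ester.

Step 10
Reactants: 13 methyl 3-(1,3-dioxolan-2-yl)-2-methoxy-4-(methoxymethoxy)-6-(2-methylprop-2-en-1-yl)benzoate; 12 7-formyl-8-methoxy-3-methylisoquinolin-6-yl trifluoromethanesulfonate
Product: 15 methyl 3-(1,3-dioxolan-2-yl)-6-[(1R,2S)-1-hydroxy-1-(8-methoxy-3-methyl-6-trifluoromethanesulfonyloxyisoquinolin-7-yl)-3-methylbut-3-en-2-yl]-2-methoxy-4-(methoxymethoxy)benzoate, via allylborane 14 (not isolated)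
Conditions: LiN(iPr)2, THF, −78 °C; (+)-Ipc2BOMe (from (−)-α-pinene); BF3·OEt2, −78 to 0 °C, then −78 °C; 12; HOCH2CH2NH2 work-up
Reagents that add atoms: none
Why: Brown asymmetric allylboration: the lithiated allyl arene is trapped on boron and should settle by 1,3-boron shift as the primary, E-configured γ-aryl allylborane; a six-membered chair transition state with the aldehyde substituent equatorial gives the anti pair (C4 S), and the isopinocampheyl groups direct attack to the Re face of the aldehyde (C3 R).

Step 11
Reactants: 15 the (1R,2S) hydroxy ester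
Product: 16 (3R,4S)-7-(1,3-dioxolan-2-yl)-8-methoxy-6-(methoxymethoxy)-3-(8-methoxy-3-methyl-6-trifluoromethanesulfonyloxyisoquinolin-7-yl)-4-(prop-1-en-2-yl)isochroman-1-one
Conditions: LiN(SiMe3)2, THF, −78 to −20 °C; AcOH
Reagents that add atoms: none
Why: Alkoxide-induced intramolecular transesterification (lactonisation) closes the six-membered isochromanone at low temperature and leaves C3 and C4 untouched.

Step 12
Reactants: 16 the isopropenyl isochromanone
Product: 17 (3R,4S)-4-(1,2-dihydroxypropan-2-yl) analogue of 16 (both epimers at the new carbinol carbon)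
Conditions: OsO4 (cat.), NMO, acetone/H2O, rt
Reagents that add atoms: N-methylmorpholine N-oxide, C[N+]1([O-])CCOCC1; water, O
Why: Upjohn dihydroxylation of the only alkene turns the isopropenyl group into a glycol, a latent methyl ketone that has no acidic C4–H and no alkene for a Heck side reaction; the new carbinol centre is not controlled because it is destroyed later.

Step 13
Reactants: 17 the glycol
Product: 18 (3R,4S)-4-(2,2,4-trimethyl-1,3-dioxolan-4-yl) analogue of 16 (acetonide lactone)
Conditions: Me2C(OMe)2, PPTS (cat.), CH2Cl2, rt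
Reagents that add atoms: 2,2-dimethoxypropane, COC(C)(C)OC
Why: Acetonide formation by transketalisation caps both hydroxyls, so the lactol hydroxyl will be the only free O–H in the coupling step.

Step 14
Reactants: 18 the acetonide lactone
Product: 19 (3R,4S)-7-(1,3-dioxolan-2-yl)-8-methoxy-6-(methoxymethoxy)-3-(8-methoxy-3-methyl-6-trifluoromethanesulfonyloxyisoquinolin-7-yl)-4-(2,2,4-trimethyl-1,3-dioxolan-4-yl)isochroman-1-ol (anomeric mixture)
Conditions: iBu2AlH, CH2Cl2, −78 °C; Rochelle salt
Reagents that add atoms: none
Why: Half-reduction of the lactone with iBu2AlH stops at the aluminium hemiacetal at −78 °C, while the aryl triflate, acetals and MOM ether survive; the anomeric centre forms as an equilibrating mixture.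

Step 15
Reactants: 19 the lactol triflate (anomeric mixture)
Product: 20 (1R,3R,4S) bridged acetal: C1 of the isochroman joined through oxygen to isoquinoline C6 (new 1,3-dioxine ring), with the ring-A dioxolane, the MOM ether and the C4 acetonide unchanged
Conditions: Pd2(dba)3 (cat.), tBuBrettPhos, K3PO4, PhMe, 90 °C
Reagents that add atoms: none
Why: Zerovalent palladium with the bulky biaryl phosphine inserts into the C6–O triflate bond, the phosphate base generates the anomeric alkoxide, which replaces triflate on divalent palladium, and C–O reductive elimination gives the aryl acetal; the closest known reaction type is palladium-catalysed C–O cross-coupling of alcohols and lactols with aryl halides or triflates, here intramolecular. The 1,3-dioxine closes as a six-membered ring through a seven-membered oxa-palladacycle (formally 6-exo attack of the anomeric oxygen on the aryl carbon). The lactol anomers interconvert through the ring-opened hydroxy aldehyde, and only the anomer whose C1 hydroxyl is cis to the C3 isoquinolinyl group (both axial, C4 side chain equatorial) can reach the metal, so C3 dictates the new C1 centre (R) under Curtin–Hammett control. The selectivity needed is C–O reductive elimination over β-hydride elimination of the palladium alkoxide and over other nucleophiles or π systems: the hindered electron-rich ligand speeds reductive elimination, the open-chain C3 hydroxyl could only close a four-membered ring, the phenol and the glycol are capped, and the substrate has neither an alkene nor a carbonyl next to C4.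

Step 16
Reactants: 20 the protected bridged acetal
Product: 21 (1R,3R,4S) bridged acetal with free ring-A phenol, free ring-A aldehyde and a 4-(1,2-dihydroxypropan-2-yl) group (both carbinol epimers)
Conditions: 3 M HCl, THF, 45 °C; NaHCO3
Reagents that add atoms: water, O
Why: Acid-catalysed hydrolysis removes the acetonide, the aryl dioxolane and the MOM ether, while the bridged acetal should persist because any opening is intramolecular and reversible and re-closes to the same bicyclic acetal.

Step 17
Reactants: 21 the glycol
Product: 22 CNP0584953.1 (target)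
Conditions: NaIO4, THF/pH 7 buffer, 0 °C to rt
Reagents that add atoms: none
Why: Malaprade glycol cleavage under near-neutral conditions releases the methyl ketone in the last operation, so the C4 centre set in step 10, now α to a carbonyl, never meets acid or base.

**Compound list**

1 | methyl orsellinate | COC(=O)c1c(C)cc(O)cc1O | starting material
2 | methyl 2-hydroxy-4-(methoxymethoxy)-6-methylbenzoate | COC(=O)c1c(C)cc(OCOC)cc1O | intermediate
3 | methyl 3-formyl-2-hydroxy-4-(methoxymethoxy)-6-methylbenzoate | COC(=O)c1c(C)cc(OCOC)c(C=O)c1O | intermediate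
4 | methyl 3-formyl-2-methoxy-4-(methoxymethoxy)-6-methylbenzoate | COC(=O)c1c(C)cc(OCOC)c(C=O)c1OC | intermediate
5 | methyl 3-(1,3-dioxolan-2-yl)-2-methoxy-4-(methoxymethoxy)-6-methylbenzoate | COC(=O)c1c(C)cc(OCOC)c(C2OCCO2)c1OC | intermediate
6 | N-methoxy-N-methylacetamide | CON(C)C(C)=O | starting material
7 | methyl 3-(1,3-dioxolan-2-yl)-2-methoxy-4-(methoxymethoxy)-6-(2-oxopropyl)benzoate | COC(=O)c1c(CC(C)=O)cc(OCOC)c(C2OCCO2)c1OC | intermediate
8 | 1-[4-(1,3-dioxolan-2-yl)-2-(hydroxymethyl)-3-methoxy-5-(methoxymethoxy)phenyl]propan-2-ol, racemic | CC(O)Cc1cc(OCOC)c(C2OCCO2)c(OC)c1CO | intermediate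
9 | 3-(1,3-dioxolan-2-yl)-2-methoxy-4-(methoxymethoxy)-6-(2-oxopropyl)benzaldehyde | CC(=O)Cc1cc(OCOC)c(C2OCCO2)c(OC)c1C=O | intermediate
10 | 7-(1,3-dioxolan-2-yl)-8-methoxy-6-(methoxymethoxy)-3-methylisoquinoline | Cc1cc2cc(OCOC)c(C3OCCO3)c(OC)c2cn1 | intermediate
11 | 6-hydroxy-8-methoxy-3-methylisoquinoline-7-carbaldehyde | Cc1cc2cc(O)c(C=O)c(OC)c2cn1 | intermediate
12 | 7-formyl-8-methoxy-3-methylisoquinolin-6-yl trifluoromethanesulfonate | Cc1cc2cc(OS(=O)(=O)C(F)(F)F)c(C=O)c(OC)c2cn1 | intermediate
13 | methyl 3-(1,3-dioxolan-2-yl)-2-methoxy-4-(methoxymethoxy)-6-(2-methylprop-2-en-1-yl)benzoate | COC(=O)c1c(CC(C)=C)cc(OCOC)c(C2OCCO2)c1OC | intermediate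
14 | methyl 6-{(1E)-3-[bis((1S,2R,3S,5S)-isopinocampheyl)boranyl]-2-methylprop-1-en-1-yl}-3-(1,3-dioxolan-2-yl)-2-methoxy-4-(methoxymethoxy)benzoate | COC(=O)c1c(/C=C(\C)CB([C@H]2C[C@H]3C[C@@H]([C@@H]2C)C3(C)C)[C@H]2C[C@H]3C[C@@H]([C@@H]2C)C3(C)C)cc(OCOC)c(C2OCCO2)c1OC | intermediate
15 | methyl 3-(1,3-dioxolan-2-yl)-6-[(1R,2S)-1-hydroxy-1-(8-methoxy-3-methyl-6-trifluoromethanesulfonyloxyisoquinolin-7-yl)-3-methylbut-3-en-2-yl]-2-methoxy-4-(methoxymethoxy)benzoate | COC(=O)c1c(OC)c(C2OCCO2)c(OCOC)cc1[C@@H]([C@@H](O)c1c(OS(=O)(=O)C(F)(F)F)cc2cc(C)ncc2c1OC)C(C)=C | intermediate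
16 | (3R,4S)-7-(1,3-dioxolan-2-yl)-8-methoxy-6-(methoxymethoxy)-3-(8-methoxy-3-methyl-6-trifluoromethanesulfonyloxyisoquinolin-7-yl)-4-(prop-1-en-2-yl)isochroman-1-one | COc1c(C2OCCO2)c(OCOC)cc2c1C(=O)O[C@@H](c1c(OS(=O)(=O)C(F)(F)F)cc3cc(C)ncc3c1OC)[C@H]2C(C)=C | intermediate
17 | (3R,4S)-4-(1,2-dihydroxypropan-2-yl) analogue of 16, both carbinol epimers | COc1c(C2OCCO2)c(OCOC)cc2c1C(=O)O[C@@H](c1c(OS(=O)(=O)C(F)(F)F)cc3cc(C)ncc3c1OC)[C@H]2C(C)(O)CO | intermediate
18 | (3R,4S)-4-(2,2,4-trimethyl-1,3-dioxolan-4-yl) analogue of 16, both epimers at the dioxolane carbon | COc1c(C2OCCO2)c(OCOC)cc2c1C(=O)O[C@@H](c1c(OS(=O)(=O)C(F)(F)F)cc3cc(C)ncc3c1OC)[C@H]2C1(C)COC(C)(C)O1 | intermediate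
19 | (3R,4S)-7-(1,3-dioxolan-2-yl)-8-methoxy-6-(methoxymethoxy)-3-(8-methoxy-3-methyl-6-trifluoromethanesulfonyloxyisoquinolin-7-yl)-4-(2,2,4-trimethyl-1,3-dioxolan-4-yl)isochroman-1-ol, anomeric mixture (key-step precursor) | COc1c(C2OCCO2)c(OCOC)cc2c1C(O)O[C@@H](c1c(OS(=O)(=O)C(F)(F)F)cc3cc(C)ncc3c1OC)[C@H]2C1(C)COC(C)(C)O1 | intermediate
20 | (1R,3R,4S) bridged acetal, C1–O–C6 dioxine closed, ring-A aldehyde as dioxolane, phenol as MOM ether, acetyl as glycol acetonide (key-step product) | COc1c(C2OCCO2)c(OCOC)cc2c1[C@H]1Oc3cc4cc(C)ncc4c(OC)c3[C@H](O1)[C@H]2C1(C)COC(C)(C)O1 | intermediate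
21 | (1R,3R,4S) bridged acetal with free phenol, free aldehyde and 4-(1,2-dihydroxypropan-2-yl) group, both carbinol epimers | COc1c(C=O)c(O)cc2c1[C@H]1Oc3cc4cc(C)ncc4c(OC)c3[C@H](O1)[C@H]2C(C)(O)CO | intermediate
22 | CNP0584953.1 | COc1c(C=O)c(O)cc2c1[C@H]1Oc3cc4cc(C)ncc4c(OC)c3[C@H](O1)[C@H]2C(C)=O | target

**Step count and risks**

Total steps: 17. Longest linear sequence: 16 steps (steps 1–8 and 10–17); step 9 is the one-step side branch from 7.

Step 15 (key step). What may go wrong: β-hydride elimination from the palladium-bound anomeric alkoxide, which would oxidise the lactol back to the lactone and reduce the aryl triflate; or cleavage of the triflate S–O bond by alkoxide before oxidative addition. The fallback gives up the metal-catalysed coupling and builds the acetal from the other oxygen under acid catalysis. It sets out from 18: Et4NOH in dioxane cleaves the triflate to give the phenol lactone F1, iBu2AlH at −78 °C gives the phenol lactol F2, and PPTS with 4 Å molecular sieves in CH2Cl2 lets the C6 phenol capture the C1 oxocarbenium ion. This returns to the route at 20.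

Step 10. What may go wrong: incomplete 1,3-boron shift or E/Z scrambling of the allylborane, which would erode the anti selectivity or move C–C bond formation to the terminal carbon; or slow addition to the hindered aldehyde. The fallback is a chromium-mediated Barbier-type allylation (Nozaki–Hiyama type), which is anti-selective whatever the geometry of the allyl halide. It sets out from 13: LiN(iPr)2 then BrCH2CH2Br gives the allylic bromide F3; catalytic CrCl2 with Mn, Me3SiCl and a chiral carbazole bis(oxazoline) ligand (enantiomer chosen for Re-face attack) adds it to 12 to give the silyl ether F4; aqueous citric acid in THF removes the silyl group. This returns to the route at 15.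

Step 16. What may go wrong: acid-induced reorganisation of the bridged acetal once the tertiary hydroxyl is free (capture of the C1 oxocarbenium ion by that hydroxyl in place of the C6 oxygen), or incomplete MOM cleavage. The fallback unmasks the ketone oxidatively first. It sets out from 20: H5IO6 in wet ethyl acetate hydrolyses the terminal acetonide and the aryl dioxolane and cleaves the glycol in the same flask to give the MOM-protected methyl ketone F5; ZnBr2 with n-PrSH in CH2Cl2 at 0 °C then removes the MOM ether. This arrives directly at 22 and bypasses 21.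

Further compounds
F1 | step 15 | (3R,4S)-3-(6-hydroxy-8-methoxy-3-methylisoquinolin-7-yl) analogue of 18 (phenol lactone) | COc1c(C2OCCO2)c(OCOC)cc2c1C(=O)O[C@@H](c1c(O)cc3cc(C)ncc3c1OC)[C@H]2C1(C)COC(C)(C)O1
F2 | step 15 | (3R,4S)-3-(6-hydroxy-8-methoxy-3-methylisoquinolin-7-yl) analogue of 19 (phenol lactol, anomeric mixture) | COc1c(C2OCCO2)c(OCOC)cc2c1C(O)O[C@@H](c1c(O)cc3cc(C)ncc3c1OC)[C@H]2C1(C)COC(C)(C)O1
F3 | step 10 | methyl 6-(1-bromo-2-methylprop-2-en-1-yl)-3-(1,3-dioxolan-2-yl)-2-methoxy-4-(methoxymethoxy)benzoate, racemic | COC(=O)c1c(C(Br)C(C)=C)cc(OCOC)c(C2OCCO2)c1OC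
F4 | step 10 | trimethylsilyl ether of 15 | COC(=O)c1c(OC)c(C2OCCO2)c(OCOC)cc1[C@@H]([C@@H](O[Si](C)(C)C)c1c(OS(=O)(=O)C(F)(F)F)cc2cc(C)ncc2c1OC)C(C)=C
F5 | step 16 | MOM ether of the target (ring-A aldehyde and acetyl group free) | COc1c(C=O)c(OCOC)cc2c1[C@H]1Oc3cc4cc(C)ncc4c(OC)c3[C@H](O1)[C@H]2C(C)=O
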